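D ends higher the more Z the flask holds: 55% at [Z] = 0.33 M, 63% at 0.65 M and 74% at 1.3 M, with [X] the same in each run. You asked for a quick number, so we reckon it as a small correction to the north run.

| flask | J | Z | X | remark | time |
|---|---|---|---|---|---|
| north | 0.13 M | 0.65 M | 0.26 M | run made earlier |  |
| west | 0.13 M | 0.33 M | 0.26 M | run made earlier |  |
| north-west | 0.13 M | 1.3 M | 0.26 M | run made earlier |  |
| gamma | 0.13 M (fed, over 25 h) | 0.650 M | 0.260 M | all else is in the flask from the start; the feed brings no volume worth counting | 20 d |
| epsilon | 0.13 M (fed, over 4.0 d) | 0.650 M | 0.260 M | all else is in the flask from the start; the feed brings no volume worth counting | 20 d |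
| theta | 0.13 M | 0.650 M | 0.260 M | everything together at the start | 20 d |
| eta | 0.13 M | 0.650 M | 0.260 M (fed, over 4.0 d) | all else is in the flask from the start; the feed brings no volume worth counting | 20 d |

| run | time / d | D / % | J / % |
|---|---|---|---|
| north | 1.67 | 34 | 23 |
| north | 2.50 | 41 | 13 |
| north | 4.00 | 54 | 4 |
| north | 8.00 | 61 | 2 |
| north | 12.0 | 63 | 0 |
| north | 20.0 | 63 | 0 |
| west | 2.08 | 24 | 42 |
| west | 3.00 | 34 | 32 |
| west | 5.00 | 43 | 16 |
| west | 8.00 | 52 | 7 |
| west | 15.0 | 53 | 3 |
| west | 25.0 | 55 | 0 |
| north-west | 2.08 | 53 | 3 |
| north-west | 3.00 | 58 | 0 |
| north-west | 5.00 | 69 | 0 |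
| north-west | 8.00 | 70 | 0 |
| north-west | 15.0 | 74 | 0 |
| north-west | 25.0 | 74 | 0 |

(standard deviation of a reading: 1.5 percentage points)



- the best flask by amount of D, in percent of the J charged; "all alike" if 1.5 percentage points covers them all (gamma / epsilon / theta / eta / all alike)
- amount of D at the end, in percent of the J charged, gamma
- amount of D at the end, in percent of the J charged, epsilon
- amount of D at the end, in percent of the J charged, theta
- amount of D at the end, in percent of the J charged, eta

1. As a rough waiting time for J we take the time of its first reading over the logarithm of its fall: 2.40 d in the west run and 0.593 d in the north-west run. The west figure is an early one and no constant, since the next west reading gives 2.63 d, so what we build on it is an estimate.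

2. The north-west run has the shorter wait and ends with more D than the west run. Dividing the gain in D by the shortening of the wait gives 0.105 d⁻¹. We call this the delay price: the fraction of the J charged that D loses for each day J lags behind X.

3. A steady feed holds its material back by half of the feed time on average. Theta has the north charges, so we take its reading, 63%. Feeding J adds lag, which gives 57.5% for gamma and 41.9% for epsilon.

4. Feeding X turns the lag into a lead, which gives 84.1% for eta, our best flask. X was not varied in the runs, so this number is an extrapolation.

5. The forecast differs from ours: 63% for gamma, 63% for epsilon, 63% for theta and 62% for eta, so all alike, reasoning that “feeding J should change little”.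

6. The flasks give 58.2% for gamma, 43.9% for epsilon, 65.5% for theta and 78.4% for eta, so the best is eta.

    X ⇌ G (K = 0.620, k = 0.0170 h⁻¹)
    J + Z → E (k = 0.0600 M⁻¹ h⁻¹)
    X → Q (k = 0.0200 h⁻¹)
    X + E → D (k = 0.230 M⁻¹ h⁻¹)

The delay price is the cost of X waiting while it decays. Of the steps tried, striking out the reaction of X to Q turns the gap between eta and epsilon most: 34 percentage points falls to 0.037 points. Our price over the 4.0 d between those flasks gives 42 points. On gamma, the price for half of 25 h gives 5.5 points below theta, and the flasks show 7.3 points.

The data come from a simulation with constants of no real substance.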